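**Retrosynthetic overview**

1. The two 4-hydroxybenzoates are cut first (Steglich esterification with MOM-protected acid 25, then MOM removal), giving diol 22. Its C5 propenol chain goes back to the C5 aldehyde of 19 (HWE olefination, i-Bu2AlH reduction).
2. Ring B (O1, C2, C3, C3a, C7a) of 19 is opened at the aryl ether bond O1–C7a: intramolecular SNAr of the C2 alkoxide of 17 on the C7a fluoride, activated by the para C5 formyl group.
3. Feature used: C2 is a benzylic ether carbon para to the oxygen of the syringyl ring C and ionises easily. Ring B is therefore closed on the arene side, at O1–C7a, so no bond to C2 or C3 of the acyclic syn diad is touched; C5, para to C7a, carries the carbon that activates the closure and later grows into the side chain.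
4. The C2–C3 bond and both stereocentres come from an Evans syn aldol of arylacetyl oxazolidinone 9 with MOM-syringaldehyde 11. Imide 9 comes from 4-fluoro-3-methoxybenzaldehyde by acetalisation, lithiation ortho to fluorine, iodination and Negishi–Reformatsky coupling.
5. Ring order: ring A (benzo) and ring C (syringyl) are bought; ring B is the only ring made, in step 11.

Key step: step 11

Remark: ring atoms are numbered as in 2,3-dihydro-1-benzofuran (O1, C2, C3, C3a, C4 to C7, C7a), and the target is taken as the (2S,3R) trans isomer that the SMILES string defines.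

**Route**

Step 1
Reactants: 1 4-fluoro-3-methoxybenzaldehyde
Product: 2 2-(4-fluoro-3-methoxyphenyl)-1,3-dioxolane
Conditions: ethylene glycol, p-TsOH (cat.), toluene, reflux, Dean–Stark
Reagents that add atoms: ethylene glycol, OCCO
Why: Acid-catalysed acetalisation with azeotropic removal of water masks the formyl group as a cyclic acetal that is stable to the amide base, the enolisation and the borohydride used later.

Step 2
Reactants: 2 2-(4-fluoro-3-methoxyphenyl)-1,3-dioxolane
Product: 4 2-(4-fluoro-3-iodo-5-methoxyphenyl)-1,3-dioxolane, via aryllithium 3 (not isolated)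
Conditions: lithium 2,2,6,6-tetramethylpiperidide (from 2,2,6,6-tetramethylpiperidine, n-BuLi), THF, −78 °C; then I2, −78 °C → rt
Reagents that add atoms: iodine, [I][I]
Why: Directed ortho-metalation, in which the hindered amide base should remove the most acidic ring proton (ortho to fluorine) rather than the proton crowded between the methoxy and dioxolanyl groups, and iodine traps the aryllithium at −78 °C before lithium fluoride can be lost.

Step 3
Reactants: 4 2-(4-fluoro-3-iodo-5-methoxyphenyl)-1,3-dioxolane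
Product: 5 ethyl 2-[5-(1,3-dioxolan-2-yl)-2-fluoro-3-methoxyphenyl]acetate
Conditions: BrZnCH2CO2Et, Pd2(dba)3 (cat.), XPhos (cat.), THF, 60 °C
Reagents that add atoms: (2-ethoxy-2-oxoethyl)zinc bromide, CCOC(=O)C[Zn]Br
Why: Negishi-type coupling of the aryl iodide with the Reformatsky zinc enolate on zerovalent palladium with a bulky biarylphosphine should form the aryl–CH2 bond without touching the acetal or the C–F bond.

Step 4
Reactants: 5 ethyl 2-[5-(1,3-dioxolan-2-yl)-2-fluoro-3-methoxyphenyl]acetate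
Product: 6 2-[5-(1,3-dioxolan-2-yl)-2-fluoro-3-methoxyphenyl]acetic acid
Conditions: LiOH, THF–H2O, rt; then 1 M HCl to pH 4, 0 °C
Reagents that add atoms: lithium hydroxide, [Li+].[OH-]
Why: Saponification of the ethyl ester, with a brief cold acidification to pH 4 that should free the acid while the cyclic acetal, which hydrolyses much more slowly than an acyclic one, survives.

Step 5
Reactants: 6 2-[5-(1,3-dioxolan-2-yl)-2-fluoro-3-methoxyphenyl]acetic acid; 7 (S)-4-benzyl-2-oxazolidinone
Product: 9 (S)-4-benzyl-3-{2-[5-(1,3-dioxolan-2-yl)-2-fluoro-3-methoxyphenyl]acetyl}oxazolidin-2-one, via mixed pivalic anhydride 8 (not isolated)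
Conditions: t-BuCOCl, Et3N, THF, −20 °C; then 7, LiCl, rt
Reagents that add atoms: none
Why: Mixed-anhydride N-acylation of the oxazolidinone promoted by LiCl and Et3N is the standard way to load an arylacetic acid onto an Evans auxiliary without strong base.

Step 6
Reactants: 10 syringaldehyde (4-hydroxy-3,5-dimethoxybenzaldehyde)
Product: 11 3,5-dimethoxy-4-(methoxymethoxy)benzaldehyde
Conditions: MOMCl, i-Pr2NEt, CH2Cl2, 0 °C → rt
Reagents that add atoms: chloromethyl methyl ether, COCCl
Why: O-Alkylation of the phenol gives a MOM ether that is stable to the boron Lewis acid, hydride, fluoride and alkoxide used later.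

Step 7
Reactants: 9 (S)-4-benzyl-3-{2-[5-(1,3-dioxolan-2-yl)-2-fluoro-3-methoxyphenyl]acetyl}oxazolidin-2-one; 11 3,5-dimethoxy-4-(methoxymethoxy)benzaldehyde
Product: 14 (S)-4-benzyl-3-{(2S,3S)-2-[5-(1,3-dioxolan-2-yl)-2-fluoro-3-methoxyphenyl]-3-hydroxy-3-[3,5-dimethoxy-4-(methoxymethoxy)phenyl]propanoyl}oxazolidin-2-one, via dibutylboron enolate 12 (not isolated), via dibutylboron aldolate 13 (not isolated)
Conditions: Bu2BOTf, i-Pr2NEt, CH2Cl2, −78 → 0 °C; then 11, −78 → 0 °C; then pH 7 buffer (NaH2PO4/Na2HPO4), MeOH, 30% H2O2, 0 °C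
Reagents that add atoms: none
Why: Evans syn aldol, in which the (Z)-boron enolate reacts through a closed chair transition state on the enolate face opposite the benzyl group of the (S)-auxiliary, which should set both new stereocentres as the (2S,3S) syn adduct (the future C3 and C2 of ring B).

Step 8
Reactants: 14 the syn aldol adduct
Product: 15 (1S,2R)-2-[5-(1,3-dioxolan-2-yl)-2-fluoro-3-methoxyphenyl]-1-[3,5-dimethoxy-4-(methoxymethoxy)phenyl]propane-1,3-diol
Conditions: LiBH4, MeOH (1 equiv), THF, 0 °C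
Reagents that add atoms: none
Why: Borohydride reduction of the imide carbonyl releases the primary alcohol and the recoverable auxiliary at 0 °C, where the α-aryl stereocentre should not epimerise; the descriptor at that carbon changes from S to R only because the CIP priorities change.

Step 9
Reactants: 15 the (1S,2R) diol
Product: 16 (1S,2R)-2-[5-(1,3-dioxolan-2-yl)-2-fluoro-3-methoxyphenyl]-1-[3,5-dimethoxy-4-(methoxymethoxy)phenyl]-3-(triisopropylsilyloxy)propan-1-ol
Conditions: i-Pr3SiCl, imidazole, DMF, 0 °C → rt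
Reagents that add atoms: chlorotriisopropylsilane, CC(C)[Si](Cl)(C(C)C)C(C)C
Why: The bulky silyl chloride should silylate the primary hydroxyl selectively over the hindered secondary benzylic one, and TIPS is the common silyl group least prone to 1,3-migration under base.

Step 10
Reactants: 16 the TIPS ether acetal
Product: 17 (1S,2R)-1-[3,5-dimethoxy-4-(methoxymethoxy)phenyl]-2-(2-fluoro-5-formyl-3-methoxyphenyl)-3-(triisopropylsilyloxy)propan-1-ol
Conditions: pyridinium p-toluenesulfonate (cat.), acetone–H2O, 50 °C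
Reagents that add atoms: water, O
Why: Mild acid-catalysed acetal hydrolysis should free the aldehyde while the aryl MOM ether, the primary TIPS ether and the benzylic alcohol, which need stronger acid to react, remain intact.

Step 11
Reactants: 17 (1S,2R)-1-[3,5-dimethoxy-4-(methoxymethoxy)phenyl]-2-(2-fluoro-5-formyl-3-methoxyphenyl)-3-(triisopropylsilyloxy)propan-1-ol
Product: 19 (2S,3R)-2-[3,5-dimethoxy-4-(methoxymethoxy)phenyl]-7-methoxy-3-[(triisopropylsilyloxy)methyl]-2,3-dihydro-1-benzofuran-5-carbaldehyde, via sodium alkoxide 18 (not isolated)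
Conditions: NaH, THF–DMPU, 0 °C → rt
Reagents that add atoms: none
Why: NaH deprotonates the secondary hydroxyl, and alkoxide 18 adds to the fluorine-bearing C7a to give a Meisenheimer adduct whose charge is delocalised onto the para C5 formyl group; loss of fluoride then restores the arene and forms O1–C7a. The closest known reaction types are the intramolecular SNAr etherification of 2-(2-fluoroaryl)ethanols to 2,3-dihydrobenzofurans and the displacement of fluoride from 4-fluorobenzaldehydes by alkoxides. Ring B (O1, C2, C3, C3a, C7a) closes by a five-membered exo addition–elimination at an aromatic carbon. No stereocentre is created: no bond to C2 or C3 is broken, so the syn (1S,2R) diad of 17 should be carried over unchanged as the trans (2S,3R) ring. The step needs chemoselectivity between the two hydroxyls, each of which could reach C7a through a five-membered ring; the TIPS ether on the primary oxygen secures it, and a hydride base is used so that no nucleophilic base adds to the aldehyde.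

Step 12
Reactants: 19 the trans dihydrobenzofuran aldehyde
Product: 20 ethyl (E)-3-{(2S,3R)-2-[3,5-dimethoxy-4-(methoxymethoxy)phenyl]-7-methoxy-3-[(triisopropylsilyloxy)methyl]-2,3-dihydro-1-benzofuran-5-yl}prop-2-enoate
Conditions: (EtO)2P(O)CH2CO2Et, NaH, THF, 0 °C → rt
Reagents that add atoms: triethyl phosphonoacetate, CCOC(=O)CP(=O)(OCC)OCC
Why: Horner–Wadsworth–Emmons olefination of the aryl aldehyde with the stabilised phosphonate anion should give the (E)-enoate.

Step 13
Reactants: 20 the (E)-enoate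
Product: 21 (E)-3-{(2S,3R)-2-[3,5-dimethoxy-4-(methoxymethoxy)phenyl]-7-methoxy-3-[(triisopropylsilyloxy)methyl]-2,3-dihydro-1-benzofuran-5-yl}prop-2-en-1-ol
Conditions: i-Bu2AlH, CH2Cl2, −78 °C; then aq potassium sodium tartrate
Reagents that add atoms: none
Why: 1,2-Reduction of the conjugated ester by the aluminium hydride at low temperature should give the (E)-allylic alcohol without touching the MOM or silyl ether.

Step 14
Reactants: 21 the allylic alcohol
Product: 22 (E)-3-{(2S,3R)-3-(hydroxymethyl)-2-[3,5-dimethoxy-4-(methoxymethoxy)phenyl]-7-methoxy-2,3-dihydro-1-benzofuran-5-yl}prop-2-en-1-ol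
Conditions: Bu4NF, THF, 0 °C → rt
Reagents that add atoms: none
Why: Fluoride-induced desilylation cleaves the primary TIPS ether, and the MOM ether and the allylic alcohol are inert to it.

Step 15
Reactants: 23 4-hydroxybenzoic acid
Product: 25 4-(methoxymethoxy)benzoic acid, via methoxymethyl ester 24 (not isolated)
Conditions: MOMCl, i-Pr2NEt, CH2Cl2, 0 °C → rt; then NaOH, MeOH–H2O, rt; then 1 M HCl to pH 4, 0 °C
Reagents that add atoms: chloromethyl methyl ether, COCCl; sodium hydroxide, [Na+].[OH-]
Why: Double O-alkylation gives the MOM ether MOM ester, and hydroxide then cleaves only the ester, so the phenol-protected acid should be obtained in one flask.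

Step 16
Reactants: 22 the diol; 25 4-(methoxymethoxy)benzoic acid (two equivalents, one for each hydroxyl)
Product: 26 the bis[4-(methoxymethoxy)benzoate] of 22, acylated at the allylic oxygen and at the C3 hydroxymethyl oxygen
Conditions: 25 (2.4 equiv), EDC·HCl (2.6 equiv), DMAP (cat.), CH2Cl2, 0 °C → rt
Reagents that add atoms: 4-(methoxymethoxy)benzoic acid (the second equivalent of 25), COCOc1ccc(C(=O)O)cc1
Why: Steglich esterification with a slight excess over two equivalents of acid 25 and carbodiimide should acylate both primary hydroxyls, each with one molecule of 25, under neutral conditions that do not ionise the electron-rich allylic alcohol.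

Step 17
Reactants: 26 the tris-MOM bis-ester
Product: 28 quiquesetinerviusin B, via tris(trimethylsilyl) ether 27 (not isolated)
Conditions: Me3SiOTf, 2,2'-bipyridyl, MeCN, 0 °C → rt; then H2O, rt
Reagents that add atoms: none
Why: Silyl triflate buffered by 2,2'-bipyridyl converts each aryl MOM ether into the aryl trimethylsilyl ether and an N-(methoxymethyl)bipyridinium salt, and water then hydrolyses the silyl ethers, so the three phenols should be freed without protic acid that would ionise the 4-alkoxycinnamyl ester or the C2 benzylic ether.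

**Compound list**

1 | 4-fluoro-3-methoxybenzaldehyde | COc1cc(C=O)ccc1F | starting material
2 | 2-(4-fluoro-3-methoxyphenyl)-1,3-dioxolane | COc1cc(C2OCCO2)ccc1F | intermediate
3 | [5-(1,3-dioxolan-2-yl)-2-fluoro-3-methoxyphenyl]lithium | COc1cc(C2OCCO2)cc([Li])c1F | intermediate
4 | 2-(4-fluoro-3-iodo-5-methoxyphenyl)-1,3-dioxolane | COc1cc(C2OCCO2)cc(I)c1F | intermediate
5 | ethyl 2-[5-(1,3-dioxolan-2-yl)-2-fluoro-3-methoxyphenyl]acetate | CCOC(=O)Cc1cc(C2OCCO2)cc(OC)c1F | intermediate
6 | 2-[5-(1,3-dioxolan-2-yl)-2-fluoro-3-methoxyphenyl]acetic acid | OC(=O)Cc1cc(C2OCCO2)cc(OC)c1F | intermediate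
7 | (S)-4-benzyl-2-oxazolidinone | O=C1N[C@@H](Cc2ccccc2)CO1 | starting material
8 | 2-[5-(1,3-dioxolan-2-yl)-2-fluoro-3-methoxyphenyl]acetic pivalic anhydride | CC(C)(C)C(=O)OC(=O)Cc1cc(C2OCCO2)cc(OC)c1F | intermediate
9 | (S)-4-benzyl-3-{2-[5-(1,3-dioxolan-2-yl)-2-fluoro-3-methoxyphenyl]acetyl}oxazolidin-2-one | O=C1OC[C@H](Cc2ccccc2)N1C(=O)Cc1cc(C2OCCO2)cc(OC)c1F | intermediate
10 | syringaldehyde (4-hydroxy-3,5-dimethoxybenzaldehyde) | COc1cc(C=O)cc(OC)c1O | starting material
11 | 3,5-dimethoxy-4-(methoxymethoxy)benzaldehyde | COCOc1c(OC)cc(C=O)cc1OC | intermediate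
12 | (Z)-dibutylboron enolate of 9 | CCCCB(CCCC)O/C(=C\c1cc(C2OCCO2)cc(OC)c1F)N1C(=O)OC[C@@H]1Cc1ccccc1 | intermediate
13 | dibutylboron aldolate of 14 (O-boryl at the carbinol oxygen) | COc1cc([C@@H](OB(CCCC)CCCC)[C@@H](C(=O)N2C(=O)OC[C@@H]2Cc2ccccc2)c2cc(C3OCCO3)cc(OC)c2F)cc(OC)c1OCOC | intermediate
14 | (S)-4-benzyl-3-{(2S,3S)-2-[5-(1,3-dioxolan-2-yl)-2-fluoro-3-methoxyphenyl]-3-hydroxy-3-[3,5-dimethoxy-4-(methoxymethoxy)phenyl]propanoyl}oxazolidin-2-one (syn) | COc1cc([C@@H](O)[C@@H](C(=O)N2C(=O)OC[C@@H]2Cc2ccccc2)c2cc(C3OCCO3)cc(OC)c2F)cc(OC)c1OCOC | intermediate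
15 | (1S,2R)-2-[5-(1,3-dioxolan-2-yl)-2-fluoro-3-methoxyphenyl]-1-[3,5-dimethoxy-4-(methoxymethoxy)phenyl]propane-1,3-diol | COc1cc([C@@H](O)[C@@H](CO)c2cc(C3OCCO3)cc(OC)c2F)cc(OC)c1OCOC | intermediate
16 | (1S,2R)-2-[5-(1,3-dioxolan-2-yl)-2-fluoro-3-methoxyphenyl]-1-[3,5-dimethoxy-4-(methoxymethoxy)phenyl]-3-(triisopropylsilyloxy)propan-1-ol | COc1cc([C@@H](O)[C@@H](CO[Si](C(C)C)(C(C)C)C(C)C)c2cc(C3OCCO3)cc(OC)c2F)cc(OC)c1OCOC | intermediate
17 | (1S,2R)-1-[3,5-dimethoxy-4-(methoxymethoxy)phenyl]-2-(2-fluoro-5-formyl-3-methoxyphenyl)-3-(triisopropylsilyloxy)propan-1-ol (syn) | COc1cc([C@@H](O)[C@@H](CO[Si](C(C)C)(C(C)C)C(C)C)c2cc(C=O)cc(OC)c2F)cc(OC)c1OCOC | intermediate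
18 | sodium alkoxide of 17 | COc1cc([C@@H]([O-])[C@@H](CO[Si](C(C)C)(C(C)C)C(C)C)c2cc(C=O)cc(OC)c2F)cc(OC)c1OCOC.[Na+] | intermediate
19 | (2S,3R)-2-[3,5-dimethoxy-4-(methoxymethoxy)phenyl]-7-methoxy-3-[(triisopropylsilyloxy)methyl]-2,3-dihydro-1-benzofuran-5-carbaldehyde (trans) | COc1cc([C@H]2Oc3c(OC)cc(C=O)cc3[C@@H]2CO[Si](C(C)C)(C(C)C)C(C)C)cc(OC)c1OCOC | intermediate
20 | ethyl (E)-3-{(2S,3R)-2-[3,5-dimethoxy-4-(methoxymethoxy)phenyl]-7-methoxy-3-[(triisopropylsilyloxy)methyl]-2,3-dihydro-1-benzofuran-5-yl}prop-2-enoate | COc1cc([C@H]2Oc3c(OC)cc(/C=C/C(=O)OCC)cc3[C@@H]2CO[Si](C(C)C)(C(C)C)C(C)C)cc(OC)c1OCOC | intermediate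
21 | (E)-3-{(2S,3R)-2-[3,5-dimethoxy-4-(methoxymethoxy)phenyl]-7-methoxy-3-[(triisopropylsilyloxy)methyl]-2,3-dihydro-1-benzofuran-5-yl}prop-2-en-1-ol | COc1cc([C@H]2Oc3c(OC)cc(/C=C/CO)cc3[C@@H]2CO[Si](C(C)C)(C(C)C)C(C)C)cc(OC)c1OCOC | intermediate
22 | (E)-3-{(2S,3R)-3-(hydroxymethyl)-2-[3,5-dimethoxy-4-(methoxymethoxy)phenyl]-7-methoxy-2,3-dihydro-1-benzofuran-5-yl}prop-2-en-1-ol | COc1cc([C@H]2Oc3c(OC)cc(/C=C/CO)cc3[C@@H]2CO)cc(OC)c1OCOC | intermediate
23 | 4-hydroxybenzoic acid | OC(=O)c1ccc(O)cc1 | starting material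
24 | methoxymethyl 4-(methoxymethoxy)benzoate | COCOC(=O)c1ccc(OCOC)cc1 | intermediate
25 | 4-(methoxymethoxy)benzoic acid | COCOc1ccc(C(=O)O)cc1 | intermediate
26 | bis[4-(methoxymethoxy)benzoate] of 22 (esters at the allylic oxygen and at the C3 hydroxymethyl oxygen) | COc1cc([C@H]2Oc3c(OC)cc(/C=C/COC(=O)c4ccc(OCOC)cc4)cc3[C@@H]2COC(=O)c2ccc(OCOC)cc2)cc(OC)c1OCOC | intermediate
27 | tris(trimethylsilyl) ether of 28 (all three phenols silylated) | COc1cc([C@H]2Oc3c(OC)cc(/C=C/COC(=O)c4ccc(O[Si](C)(C)C)cc4)cc3[C@@H]2COC(=O)c2ccc(O[Si](C)(C)C)cc2)cc(OC)c1O[Si](C)(C)C | intermediate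
28 | quiquesetinerviusin B, (2S,3R) trans | COc1cc([C@H]2Oc3c(OC)cc(/C=C/COC(=O)c4ccc(O)cc4)cc3[C@@H]2COC(=O)c2ccc(O)cc2)cc(OC)c1O | target

**Step count**

Total: 17 steps. Longest linear sequence: 15 steps (steps 1–5, 7–14, 16 and 17, from 4-fluoro-3-methoxybenzaldehyde).

**Steps most likely to fail**

Step 11 (ring closure). The sodium alkoxide may react at the formyl group of a second molecule (hemiacetal formation followed by hydride transfer of the Cannizzaro–Tishchenko or Oppenauer type) faster than it closes ring B. The silyl group may also migrate to the secondary oxygen, after which the primary oxygen would close the ring. The fallback sets out from 17 and comes back at 19, with a nitrile as the activating group during the closure. Treatment of 17 with iodine and aqueous ammonia in THF at rt should convert the aldehyde into 4-fluoro-3-methoxy-5-{(1S,2R)-1-hydroxy-1-[3,5-dimethoxy-4-(methoxymethoxy)phenyl]-3-(triisopropylsilyloxy)propan-2-yl}benzonitrile F1. NaH in THF–DMPU should cyclise F1 by the same SNAr closure, now activated by the para cyano group, to (2S,3R)-2-[3,5-dimethoxy-4-(methoxymethoxy)phenyl]-7-methoxy-3-[(triisopropylsilyloxy)methyl]-2,3-dihydro-1-benzofuran-5-carbonitrile F2. Reduction of F2 with i-Bu2AlH in toluene at −78 °C and aqueous work-up should give aldehyde 19.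

Step 17 (final deprotection). Ionisation of the 4-alkoxycinnamyl C–O bond with loss of the allylic benzoate, or opening of ring B at C2–O1, may compete with MOM cleavage under the Lewis-acidic conditions. The fallback sets out from 20 and comes back at 28; it removes the MOM group before the allylic ester exists and masks the benzoate phenols as acetates. HCl in aqueous EtOH–THF at 45 °C should remove the MOM and TIPS groups of 20 and give ethyl (E)-3-[(2S,3R)-2-(4-hydroxy-3,5-dimethoxyphenyl)-3-(hydroxymethyl)-7-methoxy-2,3-dihydro-1-benzofuran-5-yl]prop-2-enoate F3. Excess i-Bu2AlH in CH2Cl2–THF at −78 °C should reduce F3 to (E)-3-[(2S,3R)-2-(4-hydroxy-3,5-dimethoxyphenyl)-3-(hydroxymethyl)-7-methoxy-2,3-dihydro-1-benzofuran-5-yl]prop-2-en-1-ol F4. Mitsunobu esterification of F4 with 4-acetoxybenzoic acid (PPh3, DIAD, THF, 0 °C) should acylate only the two primary alcohols, because the carboxylic acid is by far the better pronucleophile than the hindered phenol, and give the bis(4-acetoxybenzoate) of F4 with free syringyl phenol F5. Pyrrolidine in CH2Cl2 at 0 °C should then remove the two aryl acetates chemoselectively and give 28.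

Step 2 (ortho-metalation and iodination). Deprotonation may be poorly regioselective (metalation between the methoxy and dioxolanyl groups), or the aryllithium may lose lithium fluoride to an aryne before it is trapped. The fallback sets out from 2 and comes back at 5, replacing the lithiation by a C–H borylation. Iridium-catalysed borylation of 2 ([Ir(OMe)(cod)]2, 4,4'-di-tert-butyl-2,2'-bipyridine, B2pin2, THF, 80 °C) should occur at the C–H bond next to the small fluorine, the other two ring C–H bonds being flanked by larger groups, and give 2-[4-fluoro-3-methoxy-5-(4,4,5,5-tetramethyl-1,3,2-dioxaborolan-2-yl)phenyl]-1,3-dioxolane F6. Suzuki–Miyaura-type coupling of F6 with ethyl bromoacetate (Pd(OAc)2, tri(1-naphthyl)phosphine, K3PO4, THF–H2O, rt) should give ester 5.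

**Further compounds**

F1 | step 11 | 4-fluoro-3-methoxy-5-{(1S,2R)-1-hydroxy-1-[3,5-dimethoxy-4-(methoxymethoxy)phenyl]-3-(triisopropylsilyloxy)propan-2-yl}benzonitrile | COc1cc([C@@H](O)[C@@H](CO[Si](C(C)C)(C(C)C)C(C)C)c2cc(C#N)cc(OC)c2F)cc(OC)c1OCOC
F2 | step 11 | (2S,3R)-2-[3,5-dimethoxy-4-(methoxymethoxy)phenyl]-7-methoxy-3-[(triisopropylsilyloxy)methyl]-2,3-dihydro-1-benzofuran-5-carbonitrile | COc1cc([C@H]2Oc3c(OC)cc(C#N)cc3[C@@H]2CO[Si](C(C)C)(C(C)C)C(C)C)cc(OC)c1OCOC
F3 | step 17 | ethyl (E)-3-[(2S,3R)-2-(4-hydroxy-3,5-dimethoxyphenyl)-3-(hydroxymethyl)-7-methoxy-2,3-dihydro-1-benzofuran-5-yl]prop-2-enoate | COc1cc([C@H]2Oc3c(OC)cc(/C=C/C(=O)OCC)cc3[C@@H]2CO)cc(OC)c1O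
F4 | step 17 | (E)-3-[(2S,3R)-2-(4-hydroxy-3,5-dimethoxyphenyl)-3-(hydroxymethyl)-7-methoxy-2,3-dihydro-1-benzofuran-5-yl]prop-2-en-1-ol | COc1cc([C@H]2Oc3c(OC)cc(/C=C/CO)cc3[C@@H]2CO)cc(OC)c1O
F5 | step 17 | bis(4-acetoxybenzoate) of F4 with free syringyl phenol | COc1cc([C@H]2Oc3c(OC)cc(/C=C/COC(=O)c4ccc(OC(C)=O)cc4)cc3[C@@H]2COC(=O)c2ccc(OC(C)=O)cc2)cc(OC)c1O
F6 | step 2 | 2-[4-fluoro-3-methoxy-5-(4,4,5,5-tetramethyl-1,3,2-dioxaborolan-2-yl)phenyl]-1,3-dioxolane | COc1cc(C2OCCO2)cc(B3OC(C)(C)C(C)(C)O3)c1F
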